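If two runs that differed in free base, 0.65 equiv on Thursday and 3.1 equiv on Monday, read alike, I could pool them and replace their curves by one mean rate. They did read alike: at 15.0 h the electrophile stood at 68% and 70%, a gap of 2 percentage points against a scatter of 2 points.

| setting | Thursday's | Monday's | oak | cedar | ash |
|---|---|---|---|---|---|
| electrophile | 0.081 M (fed, over 6.0 h) | 0.081 M (fed, over 6.0 h) | 0.081 M (fed, over 6.0 h) | 0.081 M (fed, over 6.0 h) | 0.081 M (fed, over 6.0 h) |
| nucleophile | 2 equiv | 2 equiv | 2.00 equiv | 2.00 equiv | 2.00 equiv |
| free base | 0.65 equiv | 3.1 equiv | 1.10 equiv | 2.20 equiv | 4.40 equiv |
| scavenger | 1.2 equiv | 1.2 equiv | 1.20 equiv | 1.20 equiv | 1.20 equiv |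
| remark | run made earlier; the fed solution adds 0.20 times the starting volume | run made earlier; the fed solution adds 0.20 times the starting volume | the fed solution adds 0.20 times the starting volume | the fed solution adds 0.20 times the starting volume | the fed solution adds 0.20 times the starting volume |
| time |  |  | 30 h | 30 h | 30 h |

| run | time / h | electrophile / % | product / % |
|---|---|---|---|
| Thursday's | 0.833 | 17 | 0 |
| Thursday's | 2.50 | 46 | 2 |
| Thursday's | 4.00 | 57 | 3 |
| Thursday's | 6.00 | 90 | 8 |
| Thursday's | 10.0 | 82 | 23 |
| Thursday's | 12.0 | 76 | 28 |
| Thursday's | 15.0 | 68 | 29 |
| Monday's | 1.33 | 18 | 0 |
| Monday's | 2.00 | 32 | 1 |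
| Monday's | 3.00 | 49 | 2 |
| Monday's | 4.00 | 64 | 3 |
| Monday's | 6.00 | 87 | 13 |
| Monday's | 10.0 | 80 | 18 |
| Monday's | 15.0 | 70 | 30 |

(scatter of a reading: 2 percentage points)

- charges are per starting volume, the dose included; the dosed solution carries all of it
- the numbers in the tables scatter by 2 percentage points (one standard deviation)
- percentages count the whole charge, also what has not yet gone in

- part of the electrophile that has reacted at the end, oak
- part of the electrophile that has reacted at the end, cedar
- part of the electrophile that has reacted at the end, ash
- what raising the equivalents of free base from its lowest to its highest value here does to the part of the electrophile that has reacted (changes below 5 percentage points count as none) (no change / it rises / it falls)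

The top rung I could read was the feed, which brought in a fraction 0.167 /h of the charge. For the reaction I used a reciprocal clock. The pooled fractions were 88.5% at 6.00 h and 69.0% at 15.0 h, so the reciprocal clock, the gain per hour in one over the fraction of the charge still electrophile, read 0.0355 /h. The feed was faster than this, and so the electrophile piled up during dosing and reacted mostly afterwards.

The next rung was the clock's own time, 28.2 h, beside the asked 30 h, so I expected a flask caught midway. A steady clock means that the rate falls with the square of the fraction, as it does if the nucleophile falls in step with the electrophile. It gave 49.5% reacted at the end. A fixed mean constant, the pseudo-first-order view, gave 54.4%. With this scatter I could not part the two on the readings, but a constant taken from the earlier window ignores any further fall of the nucleophile, so I committed to the clock for oak, cedar and ash, though ash at 4.40 equiv lies beyond Monday's load.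

The forecast gave 51%, 51% and 51%, slightly above mine, with no change as its trend, on the ground that the “free base therefore has no visible effect”.

The flasks gave 49.3% for oak, 49.3% for cedar and 49.4% for ash, so the trend was no change, a shift of 0.054 points.

    electrophile + nucleophile → acid set free + product (k = 0.265 /M/h)
    nucleophile + acid set free ⇌ protonated nucleophile, settled at all times (K = 3200 /M)
    acid set free + free base ⇌ salt of the base, settled at all times (K = 16.0 /M)
    nucleophile + acid set free ⇌ idle adduct, settled at all times (K = 1510 /M)
    acid set free + scavenger → scavenged by-product (k = 3.65 /M/h)

At the end of oak the nucleophile left, 51% of its charge, stood level with the electrophile left, 51%. Starting the clock from oak's electrophile of 90.0% at 6.00 h gives 15.4% reacted at 8.0 h, where oak itself stands at 15.5%.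

(The numbers in the tables were generated by integration on assumed constants; scatter was added.)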